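**Retrosynthetic overview**

- The target is the all-cis (2R,3R,4R) oxolane: H2, H3 and H4 lie on one face, which is the pattern left by face-selective hydrogenation of a furan; the CH2OH comes from an ester.
- Enabling feature: ring O–C2(aryl)–C3–CH2OH is a masked β-ketoester (the ring oxygen on C2 and the oxygenated carbon on C3 are 1,3-related), and C4(benzyl)–C5H2 is a masked α-chloroketone (C4 = carbonyl carbon, C5 = CH2Cl). A Feist–Bénary annulation joins C3–C4 (aldol) and O–C5 (O-alkylation) in one operation and gives the fully substituted furan-3-carboxylate.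
- Ring order: the furan, the only ring made, is built in step 3 and then saturated in two stages. C4=C5 is reduced enantioselectively (sets C4); C2=C3 is reduced under substrate control (sets C2 and C3 cis to C4); ester reduction comes last.
- The chloroketone comes from 1-bromo-2,4,5-trimethoxybenzene and epichlorohydrin; the β-ketoester is commercial.

Key step: step 3

Remark on the chemistry: the SMILES is read as the all-cis oxolane (2R,3R,4R); the racemic centres of 4 and 7 are erased again on the way.
Abbreviations for step 4: cod = cycloocta-1,5-diene; BArF = B[3,5-(CF3)2C6H3]4 anion; L* = 8-(di-tert-butylphosphanyloxy)-2-phenyl-5,6,7,8-tetrahydroquinoline, a chiral pyridine–phosphinite N,P ligand. Which antipode of L* gives (4R)-9 would be fixed by running both.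

**Step 1**
Reactants: 1 1-bromo-2,4,5-trimethoxybenzene; 2 (±)-epichlorohydrin
Product: 4 (±)-1-chloro-3-(2,4,5-trimethoxyphenyl)propan-2-ol, via arylmagnesium bromide 3 (not isolated)
Conditions: Mg, THF, 50 °C; then CuI (10 mol %), 2, −30 → 0 °C
Reagents that add atoms: none
Why: Copper-catalysed Grignard opening of the epoxide at its unsubstituted carbon (SN2) should leave the primary chloride untouched when quenched cold; the carbinol centre is racemic and is erased in step 2.

**Step 2**
Reactants: 4 (±)-1-chloro-3-(2,4,5-trimethoxyphenyl)propan-2-ol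
Product: 5 1-chloro-3-(2,4,5-trimethoxyphenyl)propan-2-one
Conditions: Dess–Martin periodinane, CH2Cl2, 0 °C → rt
Reagents that add atoms: none
Why: Dess–Martin oxidation of a secondary alcohol under neutral conditions should tolerate the primary chloride and the electron-rich arene and leaves no stereocentre.

**Step 3**
Reactants: 5 1-chloro-3-(2,4,5-trimethoxyphenyl)propan-2-one; 6 ethyl 3-oxo-3-(3,4,5-trimethoxyphenyl)propanoate
Product: 8 ethyl 2-(3,4,5-trimethoxyphenyl)-4-[(2,4,5-trimethoxyphenyl)methyl]furan-3-carboxylate, via hydroxydihydrofuran 7 (not isolated)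
Conditions: pyridine, EtOH, 50 °C; then p-TsOH·H2O (10 mol %), toluene, 80 °C
Reagents that add atoms: none
Why: Pyridine enolises 6, whose central carbon (future C3) adds in an aldol fashion to the ketone carbonyl of 5 (future C4); the enol oxygen of the aroyl group (the ring oxygen on C2) then displaces chloride from the neighbouring CH2Cl (future C5) to give 7, which acid dehydrates to the aromatic furan 8. The closest known reaction type is the Feist–Bénary synthesis of 2,4-disubstituted furan-3-carboxylates from β-ketoesters and α-chloroketones. The single ring closes by O-alkylation in a 5-exo-tet mode. No lasting stereocentre is formed: the carbinol carbon of 7 is lost on aromatisation, and the three stereocentres are deliberately left to steps 4 and 5. The selectivity needed is aldol addition at C=O ahead of SN2 C-alkylation at CH2Cl, which would end in the 2,5-disubstituted furan isomer; it should be secured by chloride being a poor leaving group, by the high electrophilicity of the α-chloroketone carbonyl, and by a weak amine base in a protic solvent that keeps the free enolate concentration low.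

**Step 4**
Reactants: 8 ethyl 2-(3,4,5-trimethoxyphenyl)-4-[(2,4,5-trimethoxyphenyl)methyl]furan-3-carboxylate
Product: 9 ethyl (4R)-2-(3,4,5-trimethoxyphenyl)-4-[(2,4,5-trimethoxyphenyl)methyl]-4,5-dihydrofuran-3-carboxylate
Conditions: H2 (50 bar), [Ir(cod)(L*)]BArF (2 mol %), CH2Cl2, 40 °C
Reagents that add atoms: none
Why: Proposed new method: the cationic iridium dihydride formed from the monovalent iridium precatalyst should bind and reduce only the trisubstituted, electron-rich C4=C5 enol-ether bond, because C2=C3 is tetrasubstituted and deactivated as a vinylogous carbonate by the ester, so the reaction should stop at the β-alkoxyacrylate 9 with the chiral N,P pocket choosing the face at C4; the closest known reaction type is the Ir–N,P-catalysed asymmetric hydrogenation of 3-substituted furans and benzofurans, which sets the β-carbon stereocentre in the same way.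

**Step 5**
Reactants: 9 ethyl (4R)-2-(3,4,5-trimethoxyphenyl)-4-[(2,4,5-trimethoxyphenyl)methyl]-4,5-dihydrofuran-3-carboxylate
Product: 10 ethyl (2R,3S,4R)-2-(3,4,5-trimethoxyphenyl)-4-[(2,4,5-trimethoxyphenyl)methyl]oxolane-3-carboxylate (all-cis)
Conditions: H2 (5 bar), Rh/Al2O3 (5 wt % Rh), EtOAc, 25 °C
Reagents that add atoms: none
Why: Heterogeneous syn-hydrogenation should take place on the face of C2=C3 opposite the C4 benzyl group, so the new H2 and H3 end up cis to H4 and the aryl, ester and benzyl groups all cis (substrate-controlled catalytic hydrogenation); rhodium on alumina is chosen to avoid hydrogenolysis of the new benzylic C2–O bond.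

**Step 6**
Reactants: 10 ethyl (2R,3S,4R)-2-(3,4,5-trimethoxyphenyl)-4-[(2,4,5-trimethoxyphenyl)methyl]oxolane-3-carboxylate
Product: 11 [(2R,3R,4R)-2-(3,4,5-trimethoxyphenyl)-4-[(2,4,5-trimethoxyphenyl)methyl]oxolan-3-yl]methanol (target)
Conditions: LiAlH4, THF, −20 → 0 °C
Reagents that add atoms: none
Why: Hydride reduction of the ester to the primary alcohol should be faster than enolisation at low temperature, so C3 is not epimerised; the descriptor at C3 changes from S to R only because the CIP priorities change.

**Compound list**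

1 | 1-bromo-2,4,5-trimethoxybenzene | COc1cc(OC)c(OC)cc1Br | starting material
2 | (±)-epichlorohydrin, 2-(chloromethyl)oxirane | ClCC1CO1 | starting material
3 | (2,4,5-trimethoxyphenyl)magnesium bromide | COc1cc(OC)c(OC)cc1[Mg]Br | intermediate
4 | (±)-1-chloro-3-(2,4,5-trimethoxyphenyl)propan-2-ol | COc1cc(OC)c(OC)cc1CC(O)CCl | intermediate
5 | 1-chloro-3-(2,4,5-trimethoxyphenyl)propan-2-one | COc1cc(OC)c(OC)cc1CC(=O)CCl | intermediate
6 | ethyl 3-oxo-3-(3,4,5-trimethoxyphenyl)propanoate | CCOC(=O)CC(=O)c1cc(OC)c(OC)c(OC)c1 | starting material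
7 | ethyl (±)-4-hydroxy-2-(3,4,5-trimethoxyphenyl)-4-[(2,4,5-trimethoxyphenyl)methyl]-4,5-dihydrofuran-3-carboxylate | CCOC(=O)C1=C(c2cc(OC)c(OC)c(OC)c2)OCC1(O)Cc1cc(OC)c(OC)cc1OC | intermediate
8 | ethyl 2-(3,4,5-trimethoxyphenyl)-4-[(2,4,5-trimethoxyphenyl)methyl]furan-3-carboxylate | CCOC(=O)c1c(-c2cc(OC)c(OC)c(OC)c2)occ1Cc1cc(OC)c(OC)cc1OC | intermediate
9 | ethyl (4R)-2-(3,4,5-trimethoxyphenyl)-4-[(2,4,5-trimethoxyphenyl)methyl]-4,5-dihydrofuran-3-carboxylate | COc1cc(OC)c(OC)cc1C[C@H]1COC(c2cc(OC)c(OC)c(OC)c2)=C1C(=O)OCC | intermediate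
10 | ethyl (2R,3S,4R)-2-(3,4,5-trimethoxyphenyl)-4-[(2,4,5-trimethoxyphenyl)methyl]oxolane-3-carboxylate | COc1cc(OC)c(OC)cc1C[C@H]1CO[C@@H](c2cc(OC)c(OC)c(OC)c2)[C@H]1C(=O)OCC | intermediate
11 | [(2R,3R,4R)-2-(3,4,5-trimethoxyphenyl)-4-[(2,4,5-trimethoxyphenyl)methyl]oxolan-3-yl]methanol | COc1cc(OC)c(OC)cc1C[C@H]1CO[C@@H](c2cc(OC)c(OC)c(OC)c2)[C@H]1CO | target

**Totals**

Total step count: 6. Longest linear sequence: 6 steps (1 → 4 → 5 → 8 → 9 → 10 → 11); 6 enters at step 3.

**Steps most likely to fail**

Step 4. The catalyst may not turn over on this hindered trisubstituted furan, may reduce both double bonds, or may discriminate poorly between the two faces of C4=C5. The fallback sets out from 8 and comes back at 11. Exhaustive heterogeneous hydrogenation of 8 (H2, Rh/Al2O3, EtOAc, higher pressure) delivers all hydrogen to one face and should give the racemic all-cis ester F1. LiAlH4 reduction as in step 6 should give the racemic all-cis alcohol F2. The enantiomers of F2 are then separated by preparative chromatography on a chiral stationary phase, and the (2R,3R,4R) antipode is 11.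

Step 5. Hydrogen may add from the wrong face, because the controlling aryl group sits one CH2 away from C4, or the benzylic C2–O bond may be hydrogenolysed once the oxolane has formed. The fallback sets out from 9 and comes back at 11. Saponification of 9 (LiOH, THF/H2O) should give the (4R)-4,5-dihydrofuran-3-carboxylic acid F3. Carboxylate-directed homogeneous hydrogenation with Ru(OAc)2(BINAP), using the BINAP antipode matched to C4, is a known reaction type for tetrasubstituted acrylic acids; here the catalyst chooses the face and no heterogeneous hydrogenolysis site is present, so it should give the all-cis (2R,3S,4R) acid F4. Reduction with BH3·SMe2 then gives 11.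

Step 3. SN2 C-alkylation of 6 at the CH2Cl carbon may run ahead of the aldol addition (leading to the 2,5-disubstituted furan isomer), pyridine may be quaternised by 5, or 5 may self-condense through its acidic benzylic CH2. The fallback sets out from 6 and comes back at 8. The same Feist–Bénary annulation is run with commercial 1,3-dichloroacetone, which is symmetrical, more electrophilic at the carbonyl and has no benzylic position, and should give ethyl 4-(chloromethyl)-2-(3,4,5-trimethoxyphenyl)furan-3-carboxylate F5. Friedel–Crafts alkylation of 1,2,4-trimethoxybenzene with F5 (ZnCl2, CH2Cl2, 0 °C) should occur at C5 of the arene, para to one methoxy group and ortho to another, and gives 8.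

**Further compounds**

F1 | step 4 | ethyl rac-(2R,3S,4R)-2-(3,4,5-trimethoxyphenyl)-4-[(2,4,5-trimethoxyphenyl)methyl]oxolane-3-carboxylate (racemic all-cis ester, both enantiomers) | COc1cc(OC)c(OC)cc1C[C@H]1CO[C@@H](c2cc(OC)c(OC)c(OC)c2)[C@H]1C(=O)OCC.COc1cc(OC)c(OC)cc1C[C@@H]1CO[C@H](c2cc(OC)c(OC)c(OC)c2)[C@@H]1C(=O)OCC
F2 | step 4 | rac-[(2R,3R,4R)-2-(3,4,5-trimethoxyphenyl)-4-[(2,4,5-trimethoxyphenyl)methyl]oxolan-3-yl]methanol (racemic all-cis alcohol, both enantiomers) | COc1cc(OC)c(OC)cc1C[C@H]1CO[C@@H](c2cc(OC)c(OC)c(OC)c2)[C@H]1CO.COc1cc(OC)c(OC)cc1C[C@@H]1CO[C@H](c2cc(OC)c(OC)c(OC)c2)[C@@H]1CO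
F3 | step 5 | (4R)-2-(3,4,5-trimethoxyphenyl)-4-[(2,4,5-trimethoxyphenyl)methyl]-4,5-dihydrofuran-3-carboxylic acid | COc1cc(OC)c(OC)cc1C[C@H]1COC(c2cc(OC)c(OC)c(OC)c2)=C1C(=O)O
F4 | step 5 | (2R,3S,4R)-2-(3,4,5-trimethoxyphenyl)-4-[(2,4,5-trimethoxyphenyl)methyl]oxolane-3-carboxylic acid | COc1cc(OC)c(OC)cc1C[C@H]1CO[C@@H](c2cc(OC)c(OC)c(OC)c2)[C@H]1C(=O)O
F5 | step 3 | ethyl 4-(chloromethyl)-2-(3,4,5-trimethoxyphenyl)furan-3-carboxylate | CCOC(=O)c1c(-c2cc(OC)c(OC)c(OC)c2)occ1CCl
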